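The C40 skeleton is cut by a biomimetic [5+2] cycloaddition into a labdane diene acid and a ring-B-contracted abietane hydroxyquinone; everything rests on building that quinone's ring C de novo. The key step, a gold-catalysed furan–yne phenol synthesis, exploits the C8–C9 bond as the fusion bond shared by cyclopentane ring B (C5, C7–C10) and six-membered ring C (C8, C9, C11–C14). From a monocyclic ring-A precursor bearing an ethynyl group on C10 and a 4-isopropyl-2-furyl group on C7, it forges C8–C9, closes ring B and creates aromatic ring C with the furan oxygen on C11, in one operation.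

Key step: step 9

Assumption: the labdane partner 22 (4-epi-trans-communic acid) is taken as purchasable isolated natural product and is used unprotected.

Numbering: abietane numbers for the diterpene half built here (C6 is the exocyclic carbon on C7; α = face of H5, β = face of the C10 methyl), primed labdane numbers for the other half.

**Step 1**
Reactants: 1 4-bromofuran-2-carbaldehyde
Product: 2 4-isopropylfuran-2-carbaldehyde
Conditions: i-PrZnBr, Pd(OAc)2 (2 mol %), CPhos (4 mol %), THF/toluene, 25 °C
Reagents that add atoms: isopropylzinc bromide CC(C)[Zn]Br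
Why: Negishi cross-coupling of a secondary alkylzinc halide, in which the bulky biarylphosphine makes reductive elimination faster than β-hydride elimination (no n-propyl isomer) and the organozinc tolerates the aldehyde.

**Step 2**
Reactants: 2 4-isopropylfuran-2-carbaldehyde
Product: 4 2-(4-isopropylfuran-2-yl)acetic acid, via nitrile 3 (not isolated)
Conditions: TosMIC, t-BuOK, DME, –40 °C; MeOH, reflux; then KOH, H2O/EtOH, reflux; HCl to pH 3
Reagents that add atoms: TosMIC Cc1ccc(cc1)S(=O)(=O)C[N+]#[C-]; potassium hydroxide [K+].[OH-]; water O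
Why: Van Leusen reductive cyanation turns the aldehyde into the one-carbon-homologated nitrile, and basic nitrile hydrolysis, which the acid-sensitive furan tolerates, gives the arylacetic acid.

**Step 3**
Reactants: 5 2,4,4-trimethylcyclohex-2-en-1-one
Product: 6 (R)-2,4,4-trimethylcyclohex-2-en-1-ol
Conditions: (S)-2-methyl-CBS-oxazaborolidine (10 mol %), BH3·SMe2, THF, –20 °C; MeOH quench
Reagents that add atoms: none
Why: Corey–Bakshi–Shibata reduction, in which the oxazaborolidine–borane complex binds the carbonyl anti to the larger α-methylvinyl arm and delivers hydride to one face only, should set C1 as R by 1,2-reduction.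

**Step 4**
Reactants: 6 (R)-2,4,4-trimethylcyclohex-2-en-1-ol; 4 2-(4-isopropylfuran-2-yl)acetic acid
Product: 7 (1R)-2,4,4-trimethylcyclohex-2-en-1-yl 2-(4-isopropylfuran-2-yl)acetate
Conditions: DCC, DMAP (cat.), CH2Cl2, 0 → 25 °C
Reagents that add atoms: none
Why: Steglich esterification acylates the oxygen through the N-acylpyridinium ion and leaves the carbinol stereocentre and the allylic double bond untouched.

**Step 5**
Reactants: 7 (1R)-2,4,4-trimethylcyclohex-2-en-1-yl 2-(4-isopropylfuran-2-yl)acetate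
Product: 9 (2S)-2-(4-isopropylfuran-2-yl)-2-[(1S)-2,6,6-trimethylcyclohex-2-en-1-yl]acetic acid, via silyl ketene acetal 8 (not isolated)
Conditions: LiN(SiMe3)2, THF/DMPU, –78 °C; Me3SiCl; warm to 60 °C; 1 M HCl
Reagents that add atoms: none
Why: Ireland–Claisen rearrangement, whose suprafacial [3,3] shift transfers the C1–O chirality to C5 (new C5–C7 bond on the β face, H5 α) and moves the alkene to C1=C10; a boat-like transition state of the (Z)-ketene acetal is expected to give the 2S (7β-series) epimer, and either C7 epimer is usable because C7 is equilibrated in step 12.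

**Step 6**
Reactants: 9 the acid from step 5
Product: 10 (2R)-2-(4-isopropylfuran-2-yl)-2-[(1S)-2,6,6-trimethylcyclohex-2-en-1-yl]ethan-1-ol
Conditions: LiAlH4, THF, 0 → 25 °C; Fieser work-up
Reagents that add atoms: none
Why: Hydride reduction of the carboxylic acid gives the primary alcohol without touching the furan, the trisubstituted alkene or the stereocentres (the descriptor at C7 changes only by priority).

**Step 7**
Reactants: 10 the alcohol from step 6
Product: 11 tert-butyl{(2R)-2-(4-isopropylfuran-2-yl)-2-[(1S)-2,6,6-trimethylcyclohex-2-en-1-yl]ethoxy}dimethylsilane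
Conditions: TBSCl, imidazole, DMF, 25 °C
Reagents that add atoms: tert-butyldimethylsilyl chloride CC(C)(C)[Si](C)(C)Cl
Why: Imidazole-mediated silylation masks the primary hydroxyl, which would otherwise add to the gold-activated alkyne in step 9 and be oxidised in step 10.

**Step 8**
Reactants: 11 the silyl ether from step 7
Product: 13 tert-butyl{(2R)-2-[(1S,2S)-2-ethynyl-2,6,6-trimethylcyclohexyl]-2-(4-isopropylfuran-2-yl)ethoxy}dimethylsilane, via silylalkyne 12 (not isolated)
Conditions: Fe(acac)3 (0.5 equiv), PhSiH3, Me3SiC≡CSO2Ph, EtOH, 60 °C; then K2CO3, MeOH, 25 °C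
Reagents that add atoms: phenyl (trimethylsilyl)ethynyl sulfone C[Si](C)(C)C#CS(=O)(=O)c1ccccc1
Why: Mukaiyama-type hydrogen-atom-transfer hydroalkynylation, in which an iron hydride gives H to C1, the tertiary C10 radical adds to the sulfonyl-bearing alkyne carbon and expels PhSO2 radical, attack coming anti to the pseudo-axial C5 side chain so that the alkynyl group is trans to C7 (C10 methyl β); carbonate methanolysis then removes the alkynyl silyl group.

**Step 9**
Reactants: 13 the furan–yne from step 8
Product: 14 11-hydroxy-6-(tert-butyldimethylsilyloxy)-5(6→7)abeo-abieta-8,11,13-triene (trans-fused rings A/B; 5α-H; 10β-CH3; 7β-CH2OTBS)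
Conditions: [(JohnPhos)Au(NCMe)]SbF6 (5 mol %; JohnPhos = (biphenyl-2-yl)di-tert-butylphosphine), CH2Cl2, 25 °C
Reagents that add atoms: none
Why: Monovalent gold activates the terminal alkyne and the furan C2=C3 bond attacks it in the exo-dig mode, forming the C8–C9 bond and a cyclopropyl gold carbene; this opens to a gold-carbenoid dienal whose carbonyl oxygen adds to the carbene carbon C11, and the gold-bound oxepine/arene-oxide manifold (C11–C12 bond) opens to the phenol, so that the furan oxygen ends on C11. The closest known reaction type is the Hashmi phenol synthesis (gold-catalysed furan–yne cycloisomerisation), established for three-atom tethers that give phenol-annulated five-membered rings. Ring B is closed by 5-exo-dig attack of the furan on the activated alkyne and ring C by the 6π closure that joins C11 to C12. No stereocentre is formed (C8 and C9 become arene carbons) and C5, C7 and C10 are not involved, the trans-diequatorial ethynyl and furfuryl arms on ring A holding the two π systems within reach. The step needs chemoselectivity for the furan over the silyl ether oxygen and for exo over endo attack, which the π-nucleophilic 2,4-dialkylfuran and the three-atom tether should secure; the direction of the final arene-oxide opening is not critical, because step 10 oxidises C11 and C12 alike.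

**Step 10**
Reactants: 14 the phenol from step 9
Product: 18 12-hydroxy-6-(tert-butyldimethylsilyloxy)-5(6→7)abeo-abieta-8,12-diene-11,14-dione (7β-CH2OTBS), via o-quinone 15 (not isolated), via catechol thioether 16 (not isolated), via thio-o-quinone 17 (not isolated)
Conditions: IBX (2.2 equiv), CHCl3, 25 °C, C6F5SH added after the first oxidation; then NaOH, MeOH, 25 °C; aq. HCl
Reagents that add atoms: IBX (2-iodoxybenzoic acid) O=C1OI(=O)(O)c2ccccc12; sodium hydroxide [Na+].[OH-]
Why: One-pot phenol-to-hydroxyquinone oxidation known for abietane-type phenols, in which IBX oxygenates the only free ortho position (C12), the thiol adds at C14 (C13 is blocked by isopropyl) and the catechol is reoxidised, and hydroxide displaces the thiolate by addition–elimination to give the 14-hydroxy-o-quinone, drawn as its 12-hydroxy-p-quinone tautomer.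

**Step 11**
Reactants: 18 the silyl-protected hydroxyquinone
Product: 19 6,12-dihydroxy-5(6→7)abeo-abieta-8,12-diene-11,14-dione (7β-CH2OH)
Conditions: HF·pyridine, pyridine, THF, 0 → 25 °C
Reagents that add atoms: none
Why: Fluoride-mediated cleavage of the primary silyl ether under buffered, non-basic conditions should leave the hydroxyquinone intact.

**Step 12**
Reactants: 19 the quinone alcohol
Product: 21 12-hydroxy-11,14-dioxo-5(6→7)abeo-abieta-8,12-dien-6-al with 7α-CHO (H7 β; 5α-H; 10β-CH3), via 7β-aldehyde 20 (not isolated)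
Conditions: Dess–Martin periodinane, NaHCO3, CH2Cl2, 0 °C; then Et3N, degassed CH2Cl2, 25 °C; dilute HCl
Reagents that add atoms: none
Why: Dess–Martin oxidation gives the aldehyde, and base-mediated enolisation of the doubly activated C7–H (α to the formyl group and vinylogous to the C11 carbonyl) should equilibrate C7 to the 7α epimer, whose formyl group is pseudo-equatorial on ring B and avoids the C4 methyl groups.

**Step 13**
Reactants: 21 the 7α-formyl hydroxyquinone; 22 4-epi-trans-communic acid [(E)-labda-8(17),12,14-trien-18-oic acid]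
Product: 23 the target CNP0256710.1
Conditions: BF3·OEt2, CH2Cl2, –78 → –40 °C, excess 22; aq. work-up
Reagents that add atoms: none
Why: Lewis-acid-promoted perezone-type cationic [5+2] cycloaddition, in which BF3 chelated between O11 and O12 makes C8–C9–C11–C12–C13 a 2-oxidopentadienyl cation, the diene CH2 terminus (C15') attacks C8 on the α face anti to the axial C10 methyl (the pseudo-equatorial 7α-formyl group lies near the ring plane), and the allyl cation collapses onto C13 on the same face with the propenyl arm endo under the C9=C11–C12 bridge, setting C8, C13 and C14' together.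

**Compound list**
1 | 4-bromofuran-2-carbaldehyde | O=Cc1cc(Br)co1 | starting material
2 | 4-isopropylfuran-2-carbaldehyde | O=Cc1cc(C(C)C)co1 | intermediate
3 | 2-(4-isopropylfuran-2-yl)acetonitrile | N#CCc1cc(C(C)C)co1 | intermediate
4 | 2-(4-isopropylfuran-2-yl)acetic acid | OC(=O)Cc1cc(C(C)C)co1 | intermediate
5 | 2,4,4-trimethylcyclohex-2-en-1-one | CC1=CC(C)(C)CCC1=O | starting material
6 | (R)-2,4,4-trimethylcyclohex-2-en-1-ol | O[C@@H]1CCC(C)(C)C=C1C | intermediate
7 | (1R)-2,4,4-trimethylcyclohex-2-en-1-yl 2-(4-isopropylfuran-2-yl)acetate | O=C(Cc1cc(C(C)C)co1)O[C@@H]1CCC(C)(C)C=C1C | intermediate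
8 | (Z)-trimethylsilyl ketene acetal of 7 (furyl cis to OSiMe3) | C[Si](C)(C)O/C(=C\c1cc(C(C)C)co1)O[C@@H]1CCC(C)(C)C=C1C | intermediate
9 | (2S)-2-(4-isopropylfuran-2-yl)-2-[(1S)-2,6,6-trimethylcyclohex-2-en-1-yl]acetic acid | CC1=CCCC(C)(C)[C@@H]1[C@@H](c1cc(C(C)C)co1)C(=O)O | intermediate
10 | (2R)-2-(4-isopropylfuran-2-yl)-2-[(1S)-2,6,6-trimethylcyclohex-2-en-1-yl]ethan-1-ol | CC1=CCCC(C)(C)[C@@H]1[C@@H](c1cc(C(C)C)co1)CO | intermediate
11 | tert-butyldimethylsilyl ether of 10 | CC1=CCCC(C)(C)[C@@H]1[C@@H](c1cc(C(C)C)co1)CO[Si](C)(C)C(C)(C)C | intermediate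
12 | tert-butyl{(2R)-2-(4-isopropylfuran-2-yl)-2-[(1S,2S)-2,6,6-trimethyl-2-(trimethylsilylethynyl)cyclohexyl]ethoxy}dimethylsilane | C[Si](C)(C)C#C[C@@]1(C)CCCC(C)(C)[C@@H]1[C@@H](c1cc(C(C)C)co1)CO[Si](C)(C)C(C)(C)C | intermediate
13 | tert-butyl{(2R)-2-[(1S,2S)-2-ethynyl-2,6,6-trimethylcyclohexyl]-2-(4-isopropylfuran-2-yl)ethoxy}dimethylsilane | C#C[C@@]1(C)CCCC(C)(C)[C@@H]1[C@@H](c1cc(C(C)C)co1)CO[Si](C)(C)C(C)(C)C | intermediate
14 | 11-hydroxy-6-(tert-butyldimethylsilyloxy)-5(6→7)abeo-abieta-8,11,13-triene (5α-H; 10β-CH3; 7β-CH2OTBS) | C12=C(C(O)=CC(C(C)C)=C1)[C@@]1(C)CCCC(C)(C)[C@@H]1[C@@H]2CO[Si](C)(C)C(C)(C)C | intermediate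
15 | 11,12-o-quinone of 14 | C12=C(C(=O)C(=O)C(C(C)C)=C1)[C@@]1(C)CCCC(C)(C)[C@@H]1[C@@H]2CO[Si](C)(C)C(C)(C)C | intermediate
16 | 11,12-dihydroxy-14-(pentafluorophenylthio) arene | C12=C(C(O)=C(O)C(C(C)C)=C1Sc3c(F)c(F)c(F)c(F)c3F)[C@@]1(C)CCCC(C)(C)[C@@H]1[C@@H]2CO[Si](C)(C)C(C)(C)C | intermediate
17 | 14-(pentafluorophenylthio)-11,12-o-quinone | C12=C(C(=O)C(=O)C(C(C)C)=C1Sc3c(F)c(F)c(F)c(F)c3F)[C@@]1(C)CCCC(C)(C)[C@@H]1[C@@H]2CO[Si](C)(C)C(C)(C)C | intermediate
18 | 12-hydroxy-6-(tert-butyldimethylsilyloxy)-5(6→7)abeo-abieta-8,12-diene-11,14-dione (7β-CH2OTBS) | C12=C(C(=O)C(O)=C(C(C)C)C1=O)[C@@]1(C)CCCC(C)(C)[C@@H]1[C@@H]2CO[Si](C)(C)C(C)(C)C | intermediate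
19 | 6,12-dihydroxy-5(6→7)abeo-abieta-8,12-diene-11,14-dione (7β-CH2OH) | C12=C(C(=O)C(O)=C(C(C)C)C1=O)[C@@]1(C)CCCC(C)(C)[C@@H]1[C@@H]2CO | intermediate
20 | 12-hydroxy-11,14-dioxo-5(6→7)abeo-abieta-8,12-dien-6-al, 7β-CHO epimer | C12=C(C(=O)C(O)=C(C(C)C)C1=O)[C@@]1(C)CCCC(C)(C)[C@@H]1[C@@H]2C=O | intermediate
21 | 12-hydroxy-11,14-dioxo-5(6→7)abeo-abieta-8,12-dien-6-al, 7α-CHO epimer | C12=C(C(=O)C(O)=C(C(C)C)C1=O)[C@@]1(C)CCCC(C)(C)[C@@H]1[C@H]2C=O | intermediate
22 | 4-epi-trans-communic acid, (4R,5R,9S,10R,12E)-labda-8(17),12,14-trien-18-oic acid | C=C1CC[C@@H]2[C@](C)(CCC[C@@]2(C)C(=O)O)[C@H]1C/C=C(\C)C=C | starting material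
23 | CNP0256710.1, the [5+2] adduct of 21 and 22 (C8–C15' and C13–C14' bonds; C14 ketone bridge β; 7α-CHO) | C=C1CC[C@@H]2[C@](C)(CCC[C@@]2(C)C(=O)O)[C@H]1C/C=C(\C)[C@@H]1C[C@@]23C(=O)[C@]1(C(C)C)C(=O)C(O)=C2[C@@]1(C)CCCC(C)(C)[C@@H]1[C@H]3C=O | target

Total step count: 13. Longest linear sequence: 12 steps (1 → 2 → 4 → 7 → 9 → 10 → 11 → 13 → 14 → 18 → 19 → 21 → 23).

**Steps most likely to fail**

Step 13. Facial selectivity may be poor, the free aldehyde may undergo an ene or Prins reaction with the exocyclic methylene under the Lewis acid, and the diene may oligomerise cationically. The fallback sets out from 18 and runs the cycloaddition before the alcohol is unmasked, so that the 7β-silyloxymethyl group and the C10 methyl both shield the β face and no aldehyde is present. BF3·OEt2-promoted [5+2] cycloaddition of 18 with 22 should give the silyl-protected adduct F1. HF·pyridine then gives the adduct alcohol F2. Dess–Martin oxidation gives the 7β-formyl adduct F3, which is not isolated and is equilibrated with DBU to the 7α epimer; the route is rejoined at target 23.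

Step 8. The planar tertiary C10 radical may be trapped with poor facial selectivity or be reduced before it is alkynylated. The fallback sets out from 11 and makes the quaternary centre by polar conjugate addition. Allylic oxidation at C2 (Rh2(cap)4, dirhodium tetracaprolactamate, with t-BuOOH) should give the enone F4. Nickel-catalysed conjugate addition of Et2AlC≡CSiMe3 (Ni(acac)2, DIBAL-H) anti to the C5 side chain gives the β-alkynyl ketone F5. Condensation with TsNHNH2 gives the tosylhydrazone F6 (E/Z mixture), and Caglioti-type reduction with catecholborane/NaOAc removes the carbonyl; the route is rejoined at 12, which is desilylated as in step 8.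

Step 10. The o-quinone may be over-oxidised or polymerise, and the thiol/hydroxide exchange may stay incomplete. The fallback sets out from 14 and goes through the p-quinone. Teuber oxidation with ON(SO3K)2 (KH2PO4, acetone/water) should give the 11,14-quinone F7. Conjugate addition of morpholine at C12 with aerobic reoxidation gives the aminoquinone F8. Hydrolysis of this vinylogous amide (aq. NaOH, EtOH, 50 °C; then HCl) rejoins the route at 18.

**Further compounds**
F1 | step 13 | [5+2] adduct of 18 and 22 (7β-CH2OTBS) | C=C1CC[C@@H]2[C@](C)(CCC[C@@]2(C)C(=O)O)[C@H]1C/C=C(\C)[C@@H]1C[C@@]23C(=O)[C@]1(C(C)C)C(=O)C(O)=C2[C@@]1(C)CCCC(C)(C)[C@@H]1[C@@H]3CO[Si](C)(C)C(C)(C)C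
F2 | step 13 | adduct alcohol (7β-CH2OH) | C=C1CC[C@@H]2[C@](C)(CCC[C@@]2(C)C(=O)O)[C@H]1C/C=C(\C)[C@@H]1C[C@@]23C(=O)[C@]1(C(C)C)C(=O)C(O)=C2[C@@]1(C)CCCC(C)(C)[C@@H]1[C@@H]3CO
F3 | step 13 | 7β-formyl adduct (C7 epimer of 23) | C=C1CC[C@@H]2[C@](C)(CCC[C@@]2(C)C(=O)O)[C@H]1C/C=C(\C)[C@@H]1C[C@@]23C(=O)[C@]1(C(C)C)C(=O)C(O)=C2[C@@]1(C)CCCC(C)(C)[C@@H]1[C@@H]3C=O
F4 | step 8 | cyclohexenone from allylic oxidation of 11 at C2 | CC1=CC(=O)CC(C)(C)[C@@H]1[C@@H](c1cc(C(C)C)co1)CO[Si](C)(C)C(C)(C)C
F5 | step 8 | β-(trimethylsilylethynyl) ketone (alkynyl trans to the C5 side chain) | C[Si](C)(C)C#C[C@@]1(C)CC(=O)CC(C)(C)[C@@H]1[C@@H](c1cc(C(C)C)co1)CO[Si](C)(C)C(C)(C)C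
F6 | step 8 | tosylhydrazone of F5 (E/Z mixture at C=N) | C[Si](C)(C)C#C[C@@]1(C)CC(=NNS(=O)(=O)c2ccc(C)cc2)CC(C)(C)[C@@H]1[C@@H](c1cc(C(C)C)co1)CO[Si](C)(C)C(C)(C)C
F7 | step 10 | 6-(tert-butyldimethylsilyloxy)-5(6→7)abeo-abieta-8,12-diene-11,14-dione | C12=C(C(=O)C=C(C(C)C)C1=O)[C@@]1(C)CCCC(C)(C)[C@@H]1[C@@H]2CO[Si](C)(C)C(C)(C)C
F8 | step 10 | 12-morpholino derivative of F7 | C12=C(C(=O)C(N3CCOCC3)=C(C(C)C)C1=O)[C@@]1(C)CCCC(C)(C)[C@@H]1[C@@H]2CO[Si](C)(C)C(C)(C)C
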